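## Retrosynthetic overview

1. Target 28 comes from α-face hydrogenation of the C11=C12 enol acetate 27. That comes from 11-ketone 25, made by 1,4-reduction of the tetracyclic vinylogous ester 23. These steps set C9–C12.
2. The oxepane is the last ring. The C3 tertiary OH displaces a C16 triflate made by hydroboration of the C14 isopropenyl group (19 → 23).
3. The key step is a domino on acyclic 15. C1=C14 macro-olefination gives the 14-membered cembranoid ring, a transannular C10→C1 Michael closure gives the 6/10 eunicellane, and the C9 oxygen then opens the 2,3-epoxide at C2 to give the oxolane and oxonane.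
4. 15 comes from a C9–C10 aldol of aldehyde 7 (neryl acetate plus Z-crotylboronate) with keto-phosphonate 10 (two commodity pieces), followed by Sharpless epoxidation for C2 and C3.
5. Ring order: 14 → 6 + 10 → oxolane (with oxonane) → oxepane.

Assumption: asbestinin numbering is used throughout. C1/C10 is the ring fusion, C2–O–C9 the oxolane bridge and C3–O–C16 the oxepane. C6 carries OMe, C7 carries Me, C11 carries OAc, C12 carries Me, and C14 carries C15(C17)–C16. C9, C12 and C14 are carried as epimer mixtures (no stereo label in the SMILES) until they are erased or fixed.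

## Route

Step 1
Reactants: 1 neryl acetate
Product: 2 (2Z)-3-methyl-6-oxohex-2-en-1-yl acetate
Conditions: O3 (1.0 equiv, Sudan III end-point), CH2Cl2/MeOH, −78 °C; Me2S
Reagents that add atoms: ozone, [O-][O+]=O
Why: Chemoselective ozonolysis cuts only the electron-rich 6,7-alkene, because the 2,3-alkene is deactivated by the allylic acetate, so the 2Z geometry survives.

Step 2
Reactants: 2 (2Z)-3-methyl-6-oxohex-2-en-1-yl acetate; 3 (Z)-crotylboronic acid pinacol ester
Product: 5 (2Z,6R,7R)-6-hydroxy-3,7-dimethylnona-2,8-dien-1-yl acetate, via pinacol borate ester 4 (not isolated)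
Conditions: (S)-TRIP (5 mol %), toluene, −30 °C; aq. NaHCO3 work-up
Reagents that add atoms: none
Why: Chiral-phosphoric-acid-catalysed crotylboration runs through a closed chair transition state, so the Z-crotyl geometry gives the 6,7-syn pair and (S)-TRIP directs si-face attack, setting 6R and 7R.

Step 3
Reactants: 5 (2Z,6R,7R)-6-hydroxy-3,7-dimethylnona-2,8-dien-1-yl acetate
Product: 6 (2Z,6R,7R)-6-methoxy-3,7-dimethylnona-2,8-dien-1-yl acetate
Conditions: MeOTf, 2,6-di-tert-butylpyridine, CH2Cl2, 0 °C → rt
Reagents that add atoms: methyl triflate, COS(=O)(=O)C(F)(F)F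
Why: O-alkylation with a hard methylating agent and a non-nucleophilic base installs the C6 methyl ether without touching the acetate or any stereocentre.

Step 4
Reactants: 6 (2Z,6R,7R)-6-methoxy-3,7-dimethylnona-2,8-dien-1-yl acetate
Product: 7 (2Z,6R,7R)-6-methoxy-3,7-dimethyl-9-oxonon-2-en-1-yl acetate
Conditions: PdCl2(PhCN)2 (10 mol %), CuCl2·2H2O (10 mol %), AgNO2 (5 mol %), O2 (1 atm), t-BuOH/MeNO2 15:1, rt
Reagents that add atoms: dioxygen, O=O
Why: The nitrite-modified aldehyde-selective (anti-Markovnikov) Wacker oxidation converts the allylically branched monosubstituted alkene with a nearby ether oxygen into the C9 aldehyde, and the trisubstituted alkene is inert.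

Step 5
Reactants: 8 diethyl (2-oxopropyl)phosphonate; 9 3-methylbut-3-en-2-one
Product: 10 diethyl (5-methyl-2,6-dioxoheptan-3-yl)phosphonate (all stereoisomers)
Conditions: 8 (1.5 equiv), Cs2CO3 (10 mol %), THF, 0 °C → rt, slow addition of 9
Reagents that add atoms: none
Why: Base-catalysed Michael addition of the stabilised keto-phosphonate carbanion forms C13–C14, and excess donor suppresses double addition; C12 and C14 need no control because both are reset later.

Step 6
Reactants: 10 diethyl (5-methyl-2,6-dioxoheptan-3-yl)phosphonate; 7 (2Z,6R,7R)-6-methoxy-3,7-dimethyl-9-oxonon-2-en-1-yl acetate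
Product: 12 (2Z,6R,7R)-14-(diethoxyphosphoryl)-9-hydroxy-6-methoxy-3,7,12-trimethyl-11,15-dioxohexadec-2-en-1-yl acetate, via sodium lithium dianion 11 (not isolated)
Conditions: NaH (1.0 equiv), THF, 0 °C; LDA (1.05 equiv), −78 °C; 7, −78 °C, 20 min; AcOH quench
Reagents that add atoms: none
Why: In this directed aldol addition of a dianion, NaH parks C14/C15 as the inert keto-phosphonate enolate, LDA then removes the most accessible proton of the free ketone (C10 methyl), and that enolate adds to the aldehyde at −78 °C far faster than the hindered phosphonate anion olefinates; C9 is later oxidised, so its configuration is irrelevant.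

Step 7
Reactants: 12 acyclic aldol acetate
Product: 13 (2Z,6R,7R)-14-(diethoxyphosphoryl)-1,9-dihydroxy-6-methoxy-3,7,12-trimethylhexadec-2-ene-11,15-dione
Conditions: K2CO3 (0.2 equiv), MeOH, 0 °C
Reagents that add atoms: none
Why: Zemplén-type transesterification of the primary allylic acetate is fast at 0 °C, which leaves the β-hydroxy ketone and the keto-phosphonate intact.

Step 8
Reactants: 13 allylic alcohol diol
Product: 14 (2R,3S,6R,7R)-2,3-epoxide of 13
Conditions: Ti(Oi-Pr)4 (20 mol %), D-(−)-DIPT (24 mol %), t-BuOOH, 4 Å MS, CH2Cl2, −20 °C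
Reagents that add atoms: tert-butyl hydroperoxide, CC(C)(C)OO
Why: Sharpless asymmetric epoxidation acts on the only alkene present, a Z-trisubstituted allylic alcohol of the nerol type, and D-(−)-tartrate delivers the 2R,3S epoxide under reagent control; the catalyst loading can be raised if the chelating groups slow turnover.

Step 9
Reactants: 14 epoxy diol
Product: 15 (2S,3S,6R,7R)-14-(diethoxyphosphoryl)-2,3-epoxy-6-methoxy-3,7,12-trimethyl-9,11,15-trioxohexadecanal
Conditions: Dess–Martin periodinane (2.5 equiv), CH2Cl2, 0 °C → rt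
Reagents that add atoms: none
Why: One double Dess–Martin oxidation under near-neutral conditions gives both the C1 epoxy-aldehyde and the 9,11-diketone, erasing C9 and leaving the epoxide untouched; the C2 descriptor changes only because of CIP priorities.

Step 10
Reactants: 15 acyclic epoxy-aldehyde diketo-phosphonate
Product: 18 tricyclic vinylogous ester (1S,2S,3S,6R,7R,14R; C2–O–C9 bridge; C9=C10–C11=O; 3-OH; 6-OMe; 14-acetyl), via macrocyclic epoxy-enone 16 (not isolated), via bicyclic Michael adduct 17 (not isolated)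
Conditions: LiCl (20 equiv), DBU (6 equiv), MeCN, 1 mM (syringe pump), 25 °C, then 50 °C
Reagents that add atoms: none
Why: Proposed new method: this is a one-flask Masamune–Roush macro-HWE / transannular Michael / epoxide-opening domino in which DBU/LiCl turns the 9,11-diketone into its lithium diketonate (shielding both ketones from the phosphonate carbanion), the C14 phosphonate olefinates the C1 epoxy-aldehyde to the 14-membered epoxy-enone 16, the diketonate carbon C10 adds reversibly across the ring to C1 (6-endo-trig) to give 17, and only the C1 epimer that places C14 and C3 trans on the forming five-membered ring lets the C9 enolate oxygen open the epoxide at C2 (5-exo-tet with inversion; attack by O11 would need an anti-Bredt alkene), which drains the equilibria to 1S,2S while C14 epimerises to the equatorial acetyl trans to C2; the closest known reaction types are macrocyclic HWE closures of cembranoids, transannular Michael closures of norcembranoids, and C- then O-alkylation of 1,3-diketones by epoxy electrophiles.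

Step 11
Reactants: 18 tricyclic vinylogous ester methyl ketone
Product: 19 14-isopropenyl tricyclic vinylogous ester (1S,2S,3S,6R,7R,14R)
Conditions: Ph3PCH3Br (4 equiv), KOt-Bu (3.8 equiv), THF, 0 °C → rt
Reagents that add atoms: methyltriphenylphosphonium bromide, C[P+](c1ccccc1)(c1ccccc1)c1ccccc1.[Br-]
Why: Wittig methylenation takes only the C15 methyl ketone because the C11 vinylogous ester carbonyl is too electron-rich; excess ylide covers the free C3–OH and drains any C3–O–C15 lactol through its open form, and C14 already sits in its thermodynamic configuration.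

Step 12
Reactants: 19 14-isopropenyl tricyclic vinylogous ester
Product: 21 C16 primary alcohol (1S,2S,3S,6R,7R,14S,15R), via pinacol boronate 20 (not isolated)
Conditions: HBpin, [Ir(cod)Cl]2 (2.5 mol %), dppe (5 mol %), THF, rt; then 30 % H2O2, pH 7 buffer, 0 °C
Reagents that add atoms: hydrogen peroxide, OO
Why: Catalysed anti-Markovnikov hydroboration–oxidation spares the carbonyl, and in the A(1,3)-minimised rotamer (H14 eclipsing C15=C16) hydrogen reaches C15 from the open C13 side rather than the C1/C2 side, which gives 15R.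

Step 13
Reactants: 21 C16 primary alcohol
Product: 23 tetracyclic vinylogous ester (1S,2S,3S,6R,7R,14S,15R; oxepane closed), via primary triflate 22 (not isolated)
Conditions: Tf2O (1.1 equiv), 2,6-lutidine, CH2Cl2, −78 → 0 °C
Reagents that add atoms: none
Why: In this intramolecular Williamson-type etherification the primary alcohol is triflated selectively and the C3 tertiary hydroxyl, held gauche by the trans-diequatorial C1/C14 substituents, displaces it (7-exo-tet), a closure known for this ring system; no stereocentre is touched.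

Step 14
Reactants: 23 tetracyclic vinylogous ester
Product: 25 tetracyclic 11-ketone (1S,2S,3S,6R,7R,9S,10R,14S,15R; C12 epimers), via lithium enolate 24 (not isolated)
Conditions: L-Selectride (1.2 equiv), THF, −78 °C; AcOH quench
Reagents that add atoms: none
Why: This is the 1,4-hydride reduction known for cyclic vinylogous esters such as dihydropyranones; hydride can reach C9 only from the face opposite the C3–C8 bridge (9S), and C10, being α to the ketone, settles as the cis-fused isomer with C8 and C11 trans on the oxolane (10R).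

Step 15
Reactants: 25 tetracyclic 11-ketone
Product: 27 C11=C12 enol acetate, via potassium enolate 26 (not isolated)
Conditions: KHMDS (1.2 equiv), THF, −78 °C; Ac2O
Reagents that add atoms: acetic anhydride, CC(=O)OC(C)=O
Why: Kinetic enolisation followed by O-acylation goes toward C12 because H10 is equatorial, orthogonal to the carbonyl π system and more hindered, which also avoids E1cB loss of the C9 oxygen; both C12 epimers converge on one enol acetate.

Step 16
Reactants: 27 C11=C12 enol acetate
Product: 28 target CNP0289153.2 (1S,2S,3S,6R,7R,9S,10R,11R,12R,14S,15R)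
Conditions: H2 (80 bar), [Ir(cod)(PCy3)(py)]BArF (5 mol %), CH2Cl2, rt
Reagents that add atoms: none
Why: Homogeneous syn-hydrogenation of the tetrasubstituted enol ester with a Crabtree-type catalyst occurs on the α-face because the β-face is blocked by the axial C10–C9 bond and the oxonane, so H11 and H12 enter cis and leave 11-OAc and the contra-thermodynamic axial 12-Me both β.

## Compound list

1 | neryl acetate | CC(=O)OC/C=C(/C)CCC=C(C)C | starting material
2 | (2Z)-3-methyl-6-oxohex-2-en-1-yl acetate | CC(=O)OC/C=C(/C)CCC=O | intermediate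
3 | (Z)-crotylboronic acid pinacol ester | C/C=C\CB1OC(C)(C)C(C)(C)O1 | starting material
4 | pinacol borate ester of 5 | CC(=O)OC/C=C(/C)CC[C@@H](OB1OC(C)(C)C(C)(C)O1)[C@H](C)C=C | intermediate
5 | (2Z,6R,7R)-6-hydroxy-3,7-dimethylnona-2,8-dien-1-yl acetate | CC(=O)OC/C=C(/C)CC[C@@H](O)[C@H](C)C=C | intermediate
6 | (2Z,6R,7R)-6-methoxy-3,7-dimethylnona-2,8-dien-1-yl acetate | CC(=O)OC/C=C(/C)CC[C@@H](OC)[C@H](C)C=C | intermediate
7 | (2Z,6R,7R)-6-methoxy-3,7-dimethyl-9-oxonon-2-en-1-yl acetate | CC(=O)OC/C=C(/C)CC[C@@H](OC)[C@H](C)CC=O | intermediate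
8 | diethyl (2-oxopropyl)phosphonate | CCOP(=O)(CC(C)=O)OCC | starting material
9 | 3-methylbut-3-en-2-one | CC(=O)C(C)=C | starting material
10 | diethyl (5-methyl-2,6-dioxoheptan-3-yl)phosphonate | CCOP(=O)(OCC)C(CC(C)C(C)=O)C(C)=O | intermediate
11 | sodium lithium dianion of 10 | CCOP(=O)(OCC)C(CC(C)C([O-])=C)=C(C)[O-].[Na+].[Li+] | intermediate
12 | acyclic aldol acetate | CC(=O)OC/C=C(/C)CC[C@@H](OC)[C@H](C)CC(O)CC(=O)C(C)CC(C(C)=O)P(=O)(OCC)OCC | intermediate
13 | acyclic 1,9-diol | OC/C=C(/C)CC[C@@H](OC)[C@H](C)CC(O)CC(=O)C(C)CC(C(C)=O)P(=O)(OCC)OCC | intermediate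
14 | (2R,3S)-epoxy diol | OC[C@H]1O[C@@]1(C)CC[C@@H](OC)[C@H](C)CC(O)CC(=O)C(C)CC(C(C)=O)P(=O)(OCC)OCC | intermediate
15 | epoxy-aldehyde 9,11-diketone keto-phosphonate | O=C[C@H]1O[C@@]1(C)CC[C@@H](OC)[C@H](C)CC(=O)CC(=O)C(C)CC(C(C)=O)P(=O)(OCC)OCC | intermediate
16 | 14-membered epoxy-enone (14-acetyl-2,3-epoxy-6-methoxy-3,7,12-trimethylcyclotetradec-1(14)-ene-9,11-dione) | CC(=O)C1=C[C@H]2O[C@@]2(C)CC[C@@H](OC)[C@H](C)CC(=O)CC(=O)C(C)C1 | intermediate
17 | bicyclic 6/10 Michael adduct (2,3-epoxide and 9,11-diketone retained) | CC(=O)[C@@H]1CC(C)C(=O)C2[C@H]1[C@H]3O[C@@]3(C)CC[C@@H](OC)[C@H](C)CC2=O | intermediate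
18 | tricyclic vinylogous ester, 14-acetyl, 3-OH | CO[C@@H]1CC[C@](C)(O)[C@H]2OC(C[C@H]1C)=C3C(=O)C(C)C[C@@H](C(C)=O)[C@H]23 | intermediate
19 | tricyclic vinylogous ester, 14-isopropenyl | CO[C@@H]1CC[C@](C)(O)[C@H]2OC(C[C@H]1C)=C3C(=O)C(C)C[C@@H](C(C)=C)[C@H]23 | intermediate
20 | C16 pinacol boronate | CO[C@@H]1CC[C@](C)(O)[C@H]2OC(C[C@H]1C)=C3C(=O)C(C)C[C@@H]([C@@H](C)CB4OC(C)(C)C(C)(C)O4)[C@H]23 | intermediate
21 | C16 primary alcohol | CO[C@@H]1CC[C@](C)(O)[C@H]2OC(C[C@H]1C)=C3C(=O)C(C)C[C@@H]([C@@H](C)CO)[C@H]23 | intermediate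
22 | C16 primary triflate | CO[C@@H]1CC[C@](C)(O)[C@H]2OC(C[C@H]1C)=C3C(=O)C(C)C[C@@H]([C@@H](C)COS(=O)(=O)C(F)(F)F)[C@H]23 | intermediate
23 | tetracyclic vinylogous ester | CO[C@@H]1CC[C@]2(C)OC[C@H](C)[C@@H]3CC(C)C(=O)C4=C(C[C@H]1C)O[C@H]2[C@@H]34 | intermediate
24 | lithium C10=C11 enolate | CO[C@@H]1CC[C@]2(C)OC[C@H](C)[C@@H]3CC(C)C([O-])=C4[C@H]3[C@@H]2O[C@H]4C[C@H]1C.[Li+] | intermediate
25 | tetracyclic 11-ketone | CO[C@@H]1CC[C@]2(C)OC[C@H](C)[C@@H]3CC(C)C(=O)[C@@H]4[C@H]3[C@@H]2O[C@H]4C[C@H]1C | intermediate
26 | potassium C11=C12 enolate | CO[C@@H]1CC[C@]2(C)OC[C@H](C)[C@@H]3CC(C)=C([O-])[C@@H]4[C@H]3[C@@H]2O[C@H]4C[C@H]1C.[K+] | intermediate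
27 | C11=C12 enol acetate | CO[C@@H]1CC[C@]2(C)OC[C@H](C)[C@@H]3CC(C)=C(OC(C)=O)[C@@H]4[C@H]3[C@@H]2O[C@H]4C[C@H]1C | intermediate
28 | CNP0289153.2 | CO[C@@H]1CC[C@]2(C)OC[C@H](C)[C@@H]3C[C@@H](C)[C@@H](OC(C)=O)[C@@H]4[C@H]3[C@@H]2O[C@H]4C[C@H]1C | target

## Step count and risks

Total step count: 16. Longest linear sequence: 15 (steps 1–4 and 6–16).

**Step 10 (domino macro-HWE / transannular Michael / epoxide opening).** The free diketone may interfere with the macrocyclisation, or the α-branched phosphonate may olefinate too slowly.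

The fallback sets out from 14 and keeps the C10 nucleophile masked until the large ring exists. TEMPO/PhI(OAc)2 oxidises only the primary alcohol, giving the C9-hydroxy epoxy-aldehyde F1. LiCl/DBU at high dilution then closes the 14-membered C9-hydroxy epoxy-enone F2. Dess–Martin oxidation of F2 gives 16, now isolated, and Cs2CO3 in MeCN triggers the two transannular closures. The route is rejoined at 18.

**Step 14 (1,4-reduction of a tetrasubstituted vinylogous ester).** The β-carbon may be too hindered and too electron-rich for hydride addition.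

The fallback sets out from 23 and replaces conjugate reduction by a reduce, ionise and re-oxidise sequence. Luche 1,2-reduction gives the C11 allylic alcohol F3. Et3SiH/BF3·OEt2 ionises it to the conjugated oxocarbenium ion and delivers hydride to C9 from the open face, giving the C10=C11 alkene F4. BH3·THF then H2O2 adds H10 and the C11 oxygen from the α-face, giving the 11α-alcohol F5. Dess–Martin oxidation of F5 rejoins the route at 25.

**Step 16 (hydrogenation of a tetrasubstituted enol acetate).** The alkene may be inert, or the C–O bond may be hydrogenolysed.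

The fallback sets out from 25 and moves the hydrogenation to an easier trisubstituted alkene. LDA followed by N-tert-butylbenzenesulfinimidoyl chloride dehydrogenates 25 to the C12=C13 enone F6. H2 over Pd/C adds from the α-face under neutral conditions, giving the 12R ketone F7. NaBH4 attacks from the same open face, giving the 11β-alcohol F8. Ac2O/DMAP then rejoins the route at 28.

## Further compounds

F1 | step 10 | C9-hydroxy epoxy-aldehyde | O=C[C@H]1O[C@@]1(C)CC[C@@H](OC)[C@H](C)CC(O)CC(=O)C(C)CC(C(C)=O)P(=O)(OCC)OCC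
F2 | step 10 | 14-membered C9-hydroxy epoxy-enone | CC(=O)C1=C[C@H]2O[C@@]2(C)CC[C@@H](OC)[C@H](C)CC(O)CC(=O)C(C)C1
F3 | step 14 | C11 allylic alcohol | CO[C@@H]1CC[C@]2(C)OC[C@H](C)[C@@H]3CC(C)C(O)C4=C(C[C@H]1C)O[C@H]2[C@@H]34
F4 | step 14 | C10=C11 alkene | CO[C@@H]1CC[C@]2(C)OC[C@H](C)[C@@H]3CC(C)C=C4[C@H]3[C@@H]2O[C@H]4C[C@H]1C
F5 | step 14 | 11α-alcohol | CO[C@@H]1CC[C@]2(C)OC[C@H](C)[C@@H]3CC(C)[C@H](O)[C@@H]4[C@H]3[C@@H]2O[C@H]4C[C@H]1C
F6 | step 16 | C12=C13 enone | CO[C@@H]1CC[C@]2(C)OC[C@H](C)[C@@H]3C=C(C)C(=O)[C@@H]4[C@H]3[C@@H]2O[C@H]4C[C@H]1C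
F7 | step 16 | 12R ketone | CO[C@@H]1CC[C@]2(C)OC[C@H](C)[C@@H]3C[C@@H](C)C(=O)[C@@H]4[C@H]3[C@@H]2O[C@H]4C[C@H]1C
F8 | step 16 | 11β-alcohol | CO[C@@H]1CC[C@]2(C)OC[C@H](C)[C@@H]3C[C@@H](C)[C@@H](O)[C@@H]4[C@H]3[C@@H]2O[C@H]4C[C@H]1C
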